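Ring C (the cyclobutane) is cut at two bonds, ring CH (next to C6-CH2)–ring CH2 and CMe2–CH(isopropenyl). It is the [2+2] adduct of the C=C of a C6 prenyl group and the vinyl C=C of an isoprene unit, so the precursor carries a gem-diprenyl C6 that is not a stereocentre.
Enabling feature: on ring C the isopropenyl group is cis-1,3 to the C6-CH2 arm, and its CH3 can reach the CO2H of the C8 side chain across the C7=O edge of ring A. CH3 and CO2H are therefore joined as a 2-methylidenebut-3-enyl ester, which serves as both tether and diene chromophore. Zerovalent palladium/formate later cuts this ester through a pi-allyl with two equal CH2 ends, which returns exactly CH3 and CO2H.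
The gem-diprenyl trione comes from alkylative dearomatisation of an 8-substituted 5,7-dihydroxy-cis-2,3-dimethylchromanone. Ring B (pyranone) comes from a quinine-catalysed oxa-Michael closure, and the benzylic centre from a rhodium-catalysed 1,4-addition of PhB(OH)2 to a coumarin.
Ring order: ring A (bought as an arene, dearomatised in step 6), the temporary coumarin lactone (opened in step 3), ring B (step 4), then ring C last (step 9, together with a temporary 13-membered lactone that step 10 opens).

Key step: step 9

Assumption: dearomatised compounds are drawn as the C4-enol tautomer of the target SMILES, and the sense of induction of (S)-SEGPHOS (step 2) and (−)-quinine (step 4) is taken over from the closest coumarin and ortho-tigloylphenol substrates, the mirror-image ligand and quinidine being equally available.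

Step 1
Reactants: 1 5,7-dihydroxycoumarin
Product: 2 5,7-bis(benzyloxy)coumarin
Conditions: BnBr (2.4 equiv), K2CO3, DMF, 60 °C
Reagents that add atoms: benzyl bromide, BrCc1ccccc1
Why: A Williamson ether synthesis caps both phenols, so the lactone oxygen stays the only oxygen that can later close ring B; no stereocentre is formed.

Step 2
Reactants: 2 5,7-bis(benzyloxy)coumarin; 3 phenylboronic acid
Product: 4 (S)-5,7-bis(benzyloxy)-4-phenylchroman-2-one
Conditions: Rh(acac)(C2H4)2 (3 mol%), (S)-SEGPHOS (3.3 mol%), PhB(OH)2 (5 equiv), dioxane/H2O 10:1, 60 °C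
Reagents that add atoms: phenylboronic acid 3, OB(O)c1ccccc1
Why: In this Hayashi–Miyaura asymmetric 1,4-addition to a coumarin, the bisphosphine-bound phenylrhodium species inserts the C3=C4 bond on one face and hydrolysis of the rhodium enolate releases the lactone, which sets the benzylic centre as S under ligand control.

Step 3
Reactants: 4 (S)-5,7-bis(benzyloxy)-4-phenylchroman-2-one; 5 tiglic acid
Product: 7 methyl (3S)-3-{4,6-bis(benzyloxy)-2-hydroxy-3-[(E)-2-methylbut-2-enoyl]phenyl}-3-phenylpropanoate, via 8-tigloyl lactone 6 (not isolated)
Conditions: tiglic acid (1.5 equiv), (CF3CO)2O (3 equiv), H3PO4 (cat.), CH2Cl2, 0 to 20 °C; then MeOH (excess), 20–40 °C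
Reagents that add atoms: tiglic acid 5, C/C=C(\C)C(=O)O; methanol, CO
Why: Friedel–Crafts acylation with the mixed trifluoroacetic anhydride should go to C8 (para to the 5-benzyloxy group, ortho to the 7-benzyloxy group, flanked only by the tied-back lactone oxygen, as in other 5,7-dialkoxy-chromans and -coumarins), and the acid already present then catalyses methanolysis of the crowded aryl lactone, driven by the new phenol–ketone hydrogen bond; the benzylic centre is not touched.

Step 4
Reactants: 7 methyl (3S)-3-{4,6-bis(benzyloxy)-2-hydroxy-3-[(E)-2-methylbut-2-enoyl]phenyl}-3-phenylpropanoate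
Product: 8 methyl (3S)-3-[(2R,3S)-5,7-bis(benzyloxy)-2,3-dimethyl-4-oxochroman-8-yl]-3-phenylpropanoate (cis-2,3-dimethyl)
Conditions: (−)-quinine (20 mol%), PhCl, 15 °C
Reagents that add atoms: none
Why: In this cinchona-alkaloid-catalysed intramolecular oxa-Michael addition of an ortho-tigloylphenol, the quinuclidine nitrogen deprotonates the only free phenol while the C9 hydroxyl binds the enone, so oxygen attacks one face of the (E)-alkene to set C2 as R, and the ammonium ion protonates the enolate kinetically to set C3 as S, giving the cis-2,3-dimethyl ring B.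

Step 5
Reactants: 8 methyl (3S)-3-[(2R,3S)-5,7-bis(benzyloxy)-2,3-dimethyl-4-oxochroman-8-yl]-3-phenylpropanoate
Product: 9 methyl (3S)-3-[(2R,3S)-5,7-dihydroxy-2,3-dimethyl-4-oxochroman-8-yl]-3-phenylpropanoate
Conditions: H2 (1 atm), Pd/C (10 wt%), EtOAc, 20 °C
Reagents that add atoms: none
Why: Catalytic hydrogenolysis of aryl benzyl ethers runs under neutral conditions and leaves the strongly conjugated C4 ketone, the methyl ester and the acid- and base-sensitive cis-2,3-dimethyl unit untouched.

Step 6
Reactants: 9 methyl (3S)-3-[(2R,3S)-5,7-dihydroxy-2,3-dimethyl-4-oxochroman-8-yl]-3-phenylpropanoate; 10 prenyl bromide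
Product: 13 (3S)-3-[(2R,3S)-4-hydroxy-2,3-dimethyl-6,6-bis(3-methylbut-2-enyl)-5,7-dioxo-3,5,6,7-tetrahydro-2H-chromen-8-yl]-3-phenylpropanoic acid, via hydroxy acid 11 (not isolated), via 6-prenyl acid 12 (not isolated)
Conditions: KOH (6 equiv), degassed H2O/MeOH 4:1, 0 °C, 1 h; prenyl bromide (2.4 equiv), 0 °C; then 1 M HCl to pH 3
Reagents that add atoms: prenyl bromide 10, CC(C)=CCBr; potassium hydroxide, [K+].[OH-]
Why: Saponification is followed by alkylative dearomatisation of an acylphloroglucinol-type polyanion (the reaction type that turns deoxyhumulones into lupulones): C6 is the only unsubstituted ring carbon and lies between two phenoxide oxygens, so both SN2 alkylations in protic medium end there and the second breaks aromaticity, while the polyanionic state should keep C3-H from being removed and so preserve the cis unit; C6 carries two equal groups and is not yet a stereocentre.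

Step 7
Reactants: 14 2-methyl-2-vinyloxirane (isoprene monoxide, racemic)
Product: 15 2-methylidenebut-3-en-1-ol
Conditions: LiN(iPr)2 (1.3 equiv), Et2O, −78 to 20 °C; H2O
Reagents that add atoms: none
Why: In this base-induced isomerisation of an epoxide to an allylic alcohol, the hindered amide removes a methyl proton and the C–O bond at the fully substituted carbon breaks, giving the 2-substituted diene and destroying the stereocentre of 14.

Step 8
Reactants: 13 gem-diprenyl trione acid; 15 2-methylidenebut-3-en-1-ol
Product: 16 2-methylidenebut-3-enyl (3S)-3-[(2R,3S)-4-hydroxy-2,3-dimethyl-6,6-bis(3-methylbut-2-enyl)-5,7-dioxo-3,5,6,7-tetrahydro-2H-chromen-8-yl]-3-phenylpropanoate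
Conditions: 15 (3 equiv), DCC (1.2 equiv), DMAP (1.2 equiv), CH2Cl2, 0 °C, dark
Reagents that add atoms: 2-methylidenebut-3-en-1-ol 15, C=CC(=C)CO
Why: In this Steglich esterification the carbodiimide activates the carboxylic acid, DMAP relays the acyl group to the primary allylic alcohol, and the acidic enol is parked as its DMAP salt; no stereocentre is touched.

Step 9
Reactants: 16 dienyl ester of the gem-diprenyl trione acid
Product: 17 cyclobutane-bridged 13-membered macrolactone (C6 R; ring-C CH next to C6-CH2 R; ring-C CH bearing C(=CH2)CH2O cis to that arm, R by rule but with the same spatial arrangement as S in 18; 2R,3S and benzylic S unchanged)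
Conditions: [Ir(dF(CF3)ppy)2(dtbbpy)]PF6 (2 mol%), degassed CH2Cl2 (1 mM), blue LED 450 nm, 20 °C
Reagents that add atoms: none
Why: Proposed new method: Triplet energy transfer from the excited iridium complex should reach only the 2-substituted 1,3-diene of 16 (the isolated prenyl C=C bonds lie much higher, and the chelated, un-ionised enol-trione should shed any energy by internal proton transfer); the twisted diene triplet then attacks the CH end of a prenyl group with its vinyl CH2 terminus to give a tertiary-alkyl/allyl 1,4-diradical, and after spin inversion the CMe2 radical collapses on the inner allyl terminus. The closest known reaction type is the visible-light, triplet-sensitised intramolecular [2+2] photocycloaddition of 1,3-dienes with tethered alkenes to vinylcyclobutanes, known for three-atom tethers, and what is new here is the long ester tether and the choice between two diastereotopic prenyl groups. The first bond closes the temporary 13-membered lactone ring by a 13-exo-trig radical attack, and the second closes ring C by 1,4-diradical recombination. C6 is controlled by allylic 1,3-strain about C8=C8a, which keeps the benzylic H in the plane of ring A next to O1, so the (S)-centre holds CH2CO2R above one face and tilted over C7=O, and only the prenyl group on that face is within reach, which makes C6 R. The ring-C CH next to C6-CH2 is controlled by the reacting prenyl group lying folded over C7 with the C6–CH2 bond perpendicular to its C=C plane, so it is struck on the outer face anti to C6 (giving R), and the ring-C CH bearing the vinylidene is controlled by the ansa chain, which can span the 1,3-positions of a four-membered ring only on one face (giving cis). The step needs [2+2] over [4+2] (the s-trans diene triplet cannot close to a cis-cyclohexene), head-to-head orientation (attack at the less hindered alkene carbon gives the tertiary radical), reaction at the vinyl and not the methylidene C=C (the other diradical could only join two fully substituted carbons in a smaller ring and should cleave back to 16), and cyclisation over dimerisation (high dilution, with unproductive decay of the doubly terminal diene triplet returning 16 unchanged).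

Step 10
Reactants: 17 cyclobutane-bridged macrolactone
Product: 18 (3S)-3-[(2R,3S,6R)-6-{[(1R,3S)-2,2-dimethyl-3-(prop-1-en-2-yl)cyclobutyl]methyl}-4-hydroxy-2,3-dimethyl-6-(3-methylbut-2-enyl)-5,7-dioxo-3,5,6,7-tetrahydro-2H-chromen-8-yl]-3-phenylpropanoic acid (CNP0328119.1)
Conditions: Pd(PPh3)4 (5 mol%), HCO2H (3 equiv), Et3N (3 equiv), THF, 20–40 °C
Reagents that add atoms: none
Why: In this Tsuji-type palladium-catalysed formate hydrogenolysis of an allylic ester, ionisation of the primary 2-substituted allylic carboxylate gives a pi-allyl complex with two equivalent CH2 termini, so hydride transfer can only give the isopropenyl group while the carboxylate leaves as the free acid; the poorly coordinating prenyl alkene, the quaternary C6 and all six stereocentres should stay untouched in the buffered medium.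

Compound list
1 | 5,7-dihydroxycoumarin | O=c1ccc2c(O)cc(O)cc2o1 | starting material
2 | 5,7-bis(benzyloxy)coumarin | O=c1ccc2c(OCc3ccccc3)cc(OCc3ccccc3)cc2o1 | intermediate
3 | phenylboronic acid | OB(O)c1ccccc1 | starting material
4 | (S)-5,7-bis(benzyloxy)-4-phenylchroman-2-one | O=C1C[C@@H](c2ccccc2)c2c(OCc3ccccc3)cc(OCc3ccccc3)cc2O1 | intermediate
5 | tiglic acid, (E)-2-methylbut-2-enoic acid | C/C=C(\C)C(=O)O | starting material
6 | (S)-5,7-bis(benzyloxy)-8-[(E)-2-methylbut-2-enoyl]-4-phenylchroman-2-one (8-tigloyl lactone, not isolated) | O=C1C[C@@H](c2ccccc2)c2c(OCc3ccccc3)cc(OCc3ccccc3)c(C(=O)/C(C)=C/C)c2O1 | intermediate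
7 | methyl (3S)-3-{4,6-bis(benzyloxy)-2-hydroxy-3-[(E)-2-methylbut-2-enoyl]phenyl}-3-phenylpropanoate | COC(=O)C[C@@H](c1ccccc1)c1c(OCc2ccccc2)cc(OCc2ccccc2)c(C(=O)/C(C)=C/C)c1O | intermediate
8 | methyl (3S)-3-[(2R,3S)-5,7-bis(benzyloxy)-2,3-dimethyl-4-oxochroman-8-yl]-3-phenylpropanoate | COC(=O)C[C@@H](c1ccccc1)c1c(OCc2ccccc2)cc(OCc2ccccc2)c2c1O[C@H](C)[C@H](C)C2=O | intermediate
9 | methyl (3S)-3-[(2R,3S)-5,7-dihydroxy-2,3-dimethyl-4-oxochroman-8-yl]-3-phenylpropanoate | COC(=O)C[C@@H](c1ccccc1)c1c(O)cc(O)c2c1O[C@H](C)[C@H](C)C2=O | intermediate
10 | prenyl bromide, 1-bromo-3-methylbut-2-ene | CC(C)=CCBr | starting material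
11 | (3S)-3-[(2R,3S)-5,7-dihydroxy-2,3-dimethyl-4-oxochroman-8-yl]-3-phenylpropanoic acid (hydroxy acid, not isolated) | OC(=O)C[C@@H](c1ccccc1)c1c(O)cc(O)c2c1O[C@H](C)[C@H](C)C2=O | intermediate
12 | (3S)-3-[(2R,3S)-5,7-dihydroxy-2,3-dimethyl-6-(3-methylbut-2-enyl)-4-oxochroman-8-yl]-3-phenylpropanoic acid (6-prenyl acid, not isolated) | OC(=O)C[C@@H](c1ccccc1)c1c(O)c(CC=C(C)C)c(O)c2c1O[C@H](C)[C@H](C)C2=O | intermediate
13 | (3S)-3-[(2R,3S)-4-hydroxy-2,3-dimethyl-6,6-bis(3-methylbut-2-enyl)-5,7-dioxo-3,5,6,7-tetrahydro-2H-chromen-8-yl]-3-phenylpropanoic acid | CC(C)=CCC1(CC=C(C)C)C(=O)C2=C(O)[C@@H](C)[C@@H](C)OC2=C([C@@H](CC(=O)O)c2ccccc2)C1=O | intermediate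
14 | 2-methyl-2-vinyloxirane (racemic) | CC1(C=C)CO1 | starting material
15 | 2-methylidenebut-3-en-1-ol | C=CC(=C)CO | intermediate
16 | 2-methylidenebut-3-enyl ester of 13 | CC(C)=CCC1(CC=C(C)C)C(=O)C2=C(O)[C@@H](C)[C@@H](C)OC2=C([C@@H](CC(=O)OCC(=C)C=C)c2ccccc2)C1=O | intermediate
17 | cyclobutane-bridged 13-membered macrolactone | C=C(C4)[C@@H]1C[C@H](C[C@@]2(CC=C(C)C)C(=O)C3=C(O)[C@@H](C)[C@@H](C)OC3=C([C@@H](CC(=O)O4)c3ccccc3)C2=O)C1(C)C | intermediate
18 | CNP0328119.1 | C=C(C)[C@@H]1C[C@H](C[C@@]2(CC=C(C)C)C(=O)C3=C(O)[C@@H](C)[C@@H](C)OC3=C([C@@H](CC(=O)O)c3ccccc3)C2=O)C1(C)C | target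

Total step count: 10. Longest linear sequence: 9 (steps 1–6 and 8–10; step 7 is a side branch).

Steps most likely to fail

Step 9 (labelled step). The diene triplet may relax or dimerise before it meets a prenyl group. It may also add through its methylidene terminus, or discriminate poorly between the two prenyl groups or the two alkene faces. The fallback uses known reactions only: the four-membered ring is taken from the chiral pool, and C6 is built by a second alkylative dearomatisation.
- Commercial (1S,5S)-verbenone F1 is cleaved with RuCl3 (cat.)/NaIO4 to (1S,3R)-cis-pinononic acid F2.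
- Wittig methylenation (Ph3P=CH2, excess) gives the isopropenyl acid F3.
- LiAlH4 gives the alcohol F4, and an Appel reaction (I2, PPh3, imidazole) gives the iodide F5.
- The fallback sets out from 12, which is isolated by stopping step 6 after one equivalent of 10. Its potassium salt is alkylated at C6 with F5 (KOH, DMSO/H2O) and the C6 epimers are separated.
- This comes back to the route at 18, and steps 7 to 10 fall away.

Step 6. Possible failures are competing O-alkylation, a stalled second alkylation, base-induced opening of ring B with loss of the cis-2,3 relationship, and air oxidation of the electron-rich anions. The fallback replaces SN2 chemistry under strong base by a base-free Tsuji–Trost prenylation. It sets out from 9, which is treated with tert-butyl 3-methylbut-2-enyl carbonate (2.5 equiv) and Pd(PPh3)4 in THF. O-prenylation is reversible under zerovalent palladium and C-prenylation is not, so material should funnel to C6 and give the gem-diprenyl methyl ester F6. Mild hydrolysis with Me3SnOH in 1,2-dichloroethane comes back to the route at 13.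

Step 3. Possible failures are attack of the acylating agent at C6 instead of C8, acid cleavage of the benzyl ether next to the new ketone, and premature acid-catalysed closure to a stereorandom chromanone. The fallback builds the tigloyl group in two pieces without an acylium ion.
- It sets out from 4, which undergoes Vilsmeier–Haack formylation (POCl3, DMF) to the 8-carbaldehyde F7.
- A Nozaki–Hiyama–Kishi coupling with (E)-2-iodobut-2-ene (CrCl2, NiCl2 cat., DMF), which tolerates the lactone, gives the allylic alcohol F8 as an irrelevant mixture at the carbinol carbon.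
- Dess–Martin oxidation comes back to the route at 6, which is then methanolysed to 7 with a catalytic amount of TsOH.

Further compounds
F1 | step 9 | (1S,5S)-verbenone | CC1=CC(=O)[C@H]2C[C@@H]1C2(C)C
F2 | step 9 | (1S,3R)-3-acetyl-2,2-dimethylcyclobutane-1-carboxylic acid (cis-pinononic acid) | CC(=O)[C@@H]1C[C@H](C(=O)O)C1(C)C
F3 | step 9 | (1S,3S)-2,2-dimethyl-3-(prop-1-en-2-yl)cyclobutane-1-carboxylic acid | C=C(C)[C@@H]1C[C@H](C(=O)O)C1(C)C
F4 | step 9 | [(1S,3S)-2,2-dimethyl-3-(prop-1-en-2-yl)cyclobutyl]methanol | C=C(C)[C@@H]1C[C@H](CO)C1(C)C
F5 | step 9 | (1S,3S)-1-(iodomethyl)-2,2-dimethyl-3-(prop-1-en-2-yl)cyclobutane | C=C(C)[C@@H]1C[C@H](CI)C1(C)C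
F6 | step 6 | methyl ester of 13 | CC(C)=CCC1(CC=C(C)C)C(=O)C2=C(O)[C@@H](C)[C@@H](C)OC2=C([C@@H](CC(=O)OC)c2ccccc2)C1=O
F7 | step 3 | (S)-5,7-bis(benzyloxy)-2-oxo-4-phenylchromane-8-carbaldehyde | O=C1C[C@@H](c2ccccc2)c2c(OCc3ccccc3)cc(OCc3ccccc3)c(C=O)c2O1
F8 | step 3 | (4S)-5,7-bis(benzyloxy)-8-[(E)-1-hydroxy-2-methylbut-2-enyl]-4-phenylchroman-2-one (carbinol epimers) | O=C1C[C@@H](c2ccccc2)c2c(OCc3ccccc3)cc(OCc3ccccc3)c(C(O)/C(C)=C/C)c2O1
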